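Ring C is closed last, by a formal hetero-[4+2] annulation of an aldehyde C=O with an ortho-fluoroaryl ketone. The step exploits the C4 carbonyl of ring C: it makes C3 enolisable and, standing ortho to C8a on ring A, activates a C8a–F bond towards ipso substitution. One flask operation joins C2–C3 by a catalytic enantioselective Mukaiyama aldol, which sets both stereocentres, and then O1–C8a by fluoride-triggered SNAr of the new C2 oxygen. The precursors are the (Z)-enol silane of a 2-fluoro-4,6-bis(methoxymethoxy)-3-prenylphenyl methoxymethoxymethyl ketone and 3-geranyl-4-(methoxymethoxy)benzaldehyde; acid then frees the four hydroxyls.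

Key step: step 10

Remark: flavonoid numbering is used for the chromanone (O1, C2, C3, C4, C4a, C5 to C8, C8a); ring A is the benzo ring, ring B the 2-aryl group, ring C the pyranone.

Remark (assumption): the bisphosphoramide of step 10 is the chiral Lewis base in which two cyclic phosphoramide units derived from (S)-N,N′-dimethyl-1,1′-binaphthyl-2,2′-diamine are joined at phosphorus through an N,N′-dimethylpentane-1,5-diamine linker (constitution CN(CCCCCN(C)P1(=O)N(C)c2ccc3ccccc3c2-c2c(N1C)ccc1ccccc21)P1(=O)N(C)c2ccc3ccccc3c2-c2c(N1C)ccc1ccccc21). Its (S,S) enantiomer is assumed, from the usual facial preference of this catalyst family, to deliver the enol silane to the Si face of the aldehyde; should the first run show the opposite sense, the (R,R) catalyst is used instead.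

Step 1
Reactants: 1 5-fluorobenzene-1,3-diol
Product: 2 4,6-dibromo-5-fluorobenzene-1,3-diol
Conditions: NBS (2.05 equiv), MeCN, −20 °C → rt
Reagents that add atoms: N-bromosuccinimide, O=C1CCC(=O)N1Br
Why: Electrophilic aromatic bromination should go twice, at the two equivalent carbons that are ortho to one hydroxyl and para to the other (the carbons flanking fluorine), because the carbon between the two hydroxyls is the least reactive position of a 5-substituted resorcinol.

Step 2
Reactants: 2 4,6-dibromo-5-fluorobenzene-1,3-diol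
Product: 3 1,3-dibromo-2-fluoro-4,6-bis(methoxymethoxy)benzene
Conditions: MOMCl, i-Pr2NEt, CH2Cl2, 0 °C → rt
Reagents that add atoms: chloromethyl methyl ether, COCCl
Why: Williamson-type O-alkylation turns both phenols into methoxymethyl acetals that withstand the organolithium, Lewis acid and fluoride conditions used later.

Step 3
Reactants: 3 1,3-dibromo-2-fluoro-4,6-bis(methoxymethoxy)benzene; 4 1-bromo-3-methylbut-2-ene (prenyl bromide)
Product: 6 1-bromo-2-fluoro-4,6-bis(methoxymethoxy)-3-(3-methylbut-2-en-1-yl)benzene, via aryllithium 5 (not isolated)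
Conditions: n-BuLi (1.0 equiv), THF, −78 °C; then CuBr·SMe2 (10 mol %), 4, −78 → −30 °C
Reagents that add atoms: none
Why: Bromine–lithium exchange on the symmetric dibromide can give only one monolithio species, which is kept at −78 °C to prevent loss of LiF and is trapped at the primary carbon of prenyl bromide by copper-catalysed SN2 allylation.

Step 4
Reactants: 7 methyl 2-hydroxyacetate (methyl glycolate)
Product: 8 methyl 2-(methoxymethoxy)acetate
Conditions: MOMCl, i-Pr2NEt, CH2Cl2, 0 °C → rt
Reagents that add atoms: chloromethyl methyl ether, COCCl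
Why: O-Alkylation of the primary alcohol (acetal formation) installs the small, coordinating C3 oxygen substituent that the aldol step requires.

Step 5
Reactants: 8 methyl 2-(methoxymethoxy)acetate
Product: 9 N-methoxy-2-(methoxymethoxy)-N-methylacetamide
Conditions: MeNH(OMe)·HCl, i-PrMgCl, THF, −20 °C
Reagents that add atoms: N,O-dimethylhydroxylamine hydrochloride, CNOC.Cl
Why: Aminolysis of the ester by the chloromagnesium amide of N,O-dimethylhydroxylamine gives the N-methoxy-N-methylamide that allows a single clean acylation in the next step.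

Step 6
Reactants: 6 1-bromo-2-fluoro-4,6-bis(methoxymethoxy)-3-(3-methylbut-2-en-1-yl)benzene; 9 N-methoxy-2-(methoxymethoxy)-N-methylacetamide
Product: 12 1-[2-fluoro-4,6-bis(methoxymethoxy)-3-(3-methylbut-2-en-1-yl)phenyl]-2-(methoxymethoxy)ethan-1-one, via aryllithium 10 (not isolated), via tetrahedral lithium adduct 11 (not isolated)
Conditions: n-BuLi, THF, −78 °C; then 9, −78 → −40 °C
Reagents that add atoms: none
Why: Bromine–lithium exchange followed by Weinreb ketone synthesis: the chelated tetrahedral adduct persists until work-up, so the hindered aryllithium acylates once and the carbon between fluorine and the acetal ends up carrying the acyl group.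

Step 7
Reactants: 12 1-[2-fluoro-4,6-bis(methoxymethoxy)-3-(3-methylbut-2-en-1-yl)phenyl]-2-(methoxymethoxy)ethan-1-one
Product: 14 {[(Z)-1-[2-fluoro-4,6-bis(methoxymethoxy)-3-(3-methylbut-2-en-1-yl)phenyl]-2-(methoxymethoxy)ethenyl]oxy}trimethylsilane, via lithium enolate 13 (not isolated)
Conditions: LiN(SiMe3)2, THF, −78 °C; then Me3SiCl, −78 → 0 °C
Reagents that add atoms: chlorotrimethylsilane, C[Si](C)(C)Cl
Why: Kinetic deprotonation gives a lithium enolate in which lithium bridges the enolate and α-alkoxy oxygens, so O-silylation (silyl enol ether formation) should fix the Z geometry.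

Step 8
Reactants: 15 3-bromo-4-hydroxybenzaldehyde
Product: 16 3-bromo-4-(methoxymethoxy)benzaldehyde
Conditions: MOMCl, i-Pr2NEt, CH2Cl2, 0 °C → rt
Reagents that add atoms: chloromethyl methyl ether, COCCl
Why: Williamson-type O-alkylation protects the phenol as the methoxymethyl acetal.

Step 9
Reactants: 16 3-bromo-4-(methoxymethoxy)benzaldehyde; 17 (2E)-1-bromo-3,7-dimethylocta-2,6-diene (geranyl bromide)
Product: 21 3-[(2E)-3,7-dimethylocta-2,6-dien-1-yl]-4-(methoxymethoxy)benzaldehyde, via lithium aminal alkoxide 18 (not isolated), via lithiated aminal alkoxide 19 (not isolated), via geranylated aminal alkoxide 20 (not isolated)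
Conditions: LiN(CH2CH2)2O (from morpholine and n-BuLi), THF, −78 °C; then n-BuLi, −78 °C; then CuBr·SMe2 (10 mol %), 17, −78 → −20 °C; H2O
Reagents that add atoms: none
Why: Addition of the lithium amide masks the aldehyde in the flask as an α-amino alkoxide that survives bromine–lithium exchange, copper-catalysed SN2 allylation with geranyl bromide keeps the E double bond, and aqueous work-up returns the aldehyde.

Step 10
Reactants: 14 {[(Z)-1-[2-fluoro-4,6-bis(methoxymethoxy)-3-(3-methylbut-2-en-1-yl)phenyl]-2-(methoxymethoxy)ethenyl]oxy}trimethylsilane; 21 3-[(2E)-3,7-dimethylocta-2,6-dien-1-yl]-4-(methoxymethoxy)benzaldehyde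
Product: 24 (2R,3R)-2-{3-[(2E)-3,7-dimethylocta-2,6-dien-1-yl]-4-(methoxymethoxy)phenyl}-3,5,7-tris(methoxymethoxy)-8-(3-methylbut-2-en-1-yl)-2,3-dihydro-4H-chromen-4-one, via trichlorosilyl aldolate 22 (not isolated), via cesium alkoxide 23 (not isolated)
Conditions: 21 (1.1 equiv), SiCl4 (1.2 equiv), (S,S)-bisphosphoramide (5 mol %), i-Pr2NEt (10 mol %), CH2Cl2, −78 °C; then CsF (8 equiv), DMF, −60 → 0 °C
Reagents that add atoms: none
Why: Proposed new method: the phosphoramide-bound trichlorosilyl cation activates aldehyde 21, the (Z)-enol silane 14 adds through an open transition state (C2–C3 bond) to give the chelated trichlorosilyl aldolate 22, and fluoride then strips silicon from the C2 oxygen so that alkoxide 23 attacks the fluorine-bearing C8a ortho to the C4 carbonyl and expels fluoride (O1–C8a bond). The closest known reaction types are the Lewis-base-catalysed SiCl4 Mukaiyama aldol of ketone enol silanes and glycolate silyl ketene acetals with aromatic aldehydes and the intramolecular SNAr etherification of β-hydroxy 2-fluoroaryl ketones, which are here fused in one flask. Ring C closes by a six-membered addition–elimination at sp2 carbon C8a (formally 6-exo-trig with respect to the C8a=C8 bond), through a Meisenheimer anion stabilised as the C4 enolate. C2 is set by the catalyst, which exposes the Si face of the aldehyde, and C3 by the anti preference of the open transition state when a small α-alkoxy group sits next to a bulky aryl ketone residue (by analogy with bulky esters of α-methoxyacetate); the cyclisation breaks no bond to either centre, so the anti (2R,3R) adduct becomes the trans (2R,3R) ring. The step needs the alkoxide to cyclise faster than it fragments by retro-aldol or enolises C3: the C–F bond activated by the ortho carbonyl and two meta alkoxy groups, the six-membered geometry and the low temperature favour closure, and fluoride is the one external nucleophile whose own attack at C8a is degenerate.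

Step 11
Reactants: 24 (2R,3R)-2-{3-[(2E)-3,7-dimethylocta-2,6-dien-1-yl]-4-(methoxymethoxy)phenyl}-3,5,7-tris(methoxymethoxy)-8-(3-methylbut-2-en-1-yl)-2,3-dihydro-4H-chromen-4-one
Product: 25 Sanggenol C, (2R,3R)-2-{3-[(2E)-3,7-dimethylocta-2,6-dien-1-yl]-4-hydroxyphenyl}-3,5,7-trihydroxy-8-(3-methylbut-2-en-1-yl)-2,3-dihydro-4H-chromen-4-one
Conditions: HCl (3 M aq), MeOH, 45 °C
Reagents that add atoms: none
Why: Acid-catalysed acetal exchange with methanol (transacetalisation) removes the three aryl acetals and the C3 acetal as dimethoxymethane under conditions of the kind used for prenylated flavonoids, without touching C2 or C3.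

Compound list
1 | 5-fluorobenzene-1,3-diol (5-fluororesorcinol) | Oc1cc(O)cc(F)c1 | starting material
2 | 4,6-dibromo-5-fluorobenzene-1,3-diol | Oc1cc(O)c(Br)c(F)c1Br | intermediate
3 | 1,3-dibromo-2-fluoro-4,6-bis(methoxymethoxy)benzene | COCOc1cc(OCOC)c(Br)c(F)c1Br | intermediate
4 | 1-bromo-3-methylbut-2-ene (prenyl bromide) | CC(C)=CCBr | starting material
5 | [3-bromo-2-fluoro-4,6-bis(methoxymethoxy)phenyl]lithium | [Li]c1c(F)c(Br)c(OCOC)cc1OCOC | intermediate
6 | 1-bromo-2-fluoro-4,6-bis(methoxymethoxy)-3-(3-methylbut-2-en-1-yl)benzene | COCOc1cc(OCOC)c(CC=C(C)C)c(F)c1Br | intermediate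
7 | methyl 2-hydroxyacetate (methyl glycolate) | COC(=O)CO | starting material
8 | methyl 2-(methoxymethoxy)acetate | COCOCC(=O)OC | intermediate
9 | N-methoxy-2-(methoxymethoxy)-N-methylacetamide | COCOCC(=O)N(C)OC | intermediate
10 | [2-fluoro-4,6-bis(methoxymethoxy)-3-(3-methylbut-2-en-1-yl)phenyl]lithium | [Li]c1c(F)c(CC=C(C)C)c(OCOC)cc1OCOC | intermediate
11 | lithium 1-[2-fluoro-4,6-bis(methoxymethoxy)-3-(3-methylbut-2-en-1-yl)phenyl]-1-[methoxy(methyl)amino]-2-(methoxymethoxy)ethan-1-olate | [Li]OC(COCOC)(N(C)OC)c1c(F)c(CC=C(C)C)c(OCOC)cc1OCOC | intermediate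
12 | 1-[2-fluoro-4,6-bis(methoxymethoxy)-3-(3-methylbut-2-en-1-yl)phenyl]-2-(methoxymethoxy)ethan-1-one | COCOCC(=O)c1c(F)c(CC=C(C)C)c(OCOC)cc1OCOC | intermediate
13 | lithium (Z)-1-[2-fluoro-4,6-bis(methoxymethoxy)-3-(3-methylbut-2-en-1-yl)phenyl]-2-(methoxymethoxy)ethen-1-olate | [Li]O/C(=C\OCOC)c1c(F)c(CC=C(C)C)c(OCOC)cc1OCOC | intermediate
14 | {[(Z)-1-[2-fluoro-4,6-bis(methoxymethoxy)-3-(3-methylbut-2-en-1-yl)phenyl]-2-(methoxymethoxy)ethenyl]oxy}trimethylsilane | COCO/C=C(\O[Si](C)(C)C)c1c(F)c(CC=C(C)C)c(OCOC)cc1OCOC | intermediate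
15 | 3-bromo-4-hydroxybenzaldehyde | O=Cc1ccc(O)c(Br)c1 | starting material
16 | 3-bromo-4-(methoxymethoxy)benzaldehyde | COCOc1ccc(C=O)cc1Br | intermediate
17 | (2E)-1-bromo-3,7-dimethylocta-2,6-diene (geranyl bromide) | CC(C)=CCC/C(C)=C/CBr | starting material
18 | lithium [3-bromo-4-(methoxymethoxy)phenyl](morpholin-4-yl)methanolate | [Li]OC(N1CCOCC1)c1ccc(OCOC)c(Br)c1 | intermediate
19 | lithium [3-lithio-4-(methoxymethoxy)phenyl](morpholin-4-yl)methanolate | [Li]OC(N1CCOCC1)c1ccc(OCOC)c([Li])c1 | intermediate
20 | lithium {3-[(2E)-3,7-dimethylocta-2,6-dien-1-yl]-4-(methoxymethoxy)phenyl}(morpholin-4-yl)methanolate | [Li]OC(N1CCOCC1)c1ccc(OCOC)c(C/C=C(\C)CCC=C(C)C)c1 | intermediate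
21 | 3-[(2E)-3,7-dimethylocta-2,6-dien-1-yl]-4-(methoxymethoxy)benzaldehyde | COCOc1ccc(C=O)cc1C/C=C(\C)CCC=C(C)C | intermediate
22 | (2R,3R)-3-{3-[(2E)-3,7-dimethylocta-2,6-dien-1-yl]-4-(methoxymethoxy)phenyl}-1-[2-fluoro-4,6-bis(methoxymethoxy)-3-(3-methylbut-2-en-1-yl)phenyl]-2-(methoxymethoxy)-3-[(trichlorosilyl)oxy]propan-1-one | CC(C)=CCC/C(C)=C/Cc1cc([C@H]([C@@H](OCOC)C(=O)c2c(F)c(CC=C(C)C)c(OCOC)cc2OCOC)O[Si](Cl)(Cl)Cl)ccc1OCOC | intermediate
23 | cesium (1R,2R)-1-{3-[(2E)-3,7-dimethylocta-2,6-dien-1-yl]-4-(methoxymethoxy)phenyl}-3-[2-fluoro-4,6-bis(methoxymethoxy)-3-(3-methylbut-2-en-1-yl)phenyl]-2-(methoxymethoxy)-3-oxopropan-1-olate | CC(C)=CCC/C(C)=C/Cc1cc([C@H]([C@@H](OCOC)C(=O)c2c(F)c(CC=C(C)C)c(OCOC)cc2OCOC)[O-])ccc1OCOC.[Cs+] | intermediate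
24 | (2R,3R)-2-{3-[(2E)-3,7-dimethylocta-2,6-dien-1-yl]-4-(methoxymethoxy)phenyl}-3,5,7-tris(methoxymethoxy)-8-(3-methylbut-2-en-1-yl)-2,3-dihydro-4H-chromen-4-one | CC(C)=CCC/C(C)=C/Cc1cc([C@H]2Oc3c(CC=C(C)C)c(OCOC)cc(OCOC)c3C(=O)[C@@H]2OCOC)ccc1OCOC | intermediate
25 | Sanggenol C, (2R,3R)-2-{3-[(2E)-3,7-dimethylocta-2,6-dien-1-yl]-4-hydroxyphenyl}-3,5,7-trihydroxy-8-(3-methylbut-2-en-1-yl)-2,3-dihydro-4H-chromen-4-one | CC(C)=CCC/C(C)=C/Cc1cc([C@H]2Oc3c(CC=C(C)C)c(O)cc(O)c3C(=O)[C@@H]2O)ccc1O | target

Total step count: 11 steps.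
Longest linear sequence: 7 steps (steps 1, 2, 3, 6, 7, 10 and 11, from 5-fluorobenzene-1,3-diol).

Steps most likely to fail

Step 10. When fluoride frees the C2 oxygen, the alkoxide may fragment by retro-aldol and recombine outside catalyst control, or the open transition state may not deliver the anti adduct cleanly; either process would erode the configuration at C2 or C3. The fallback uses known chemistry only, makes the two bonds in separate steps and introduces the C3 oxygen last under substrate control. It sets out from bromide 6 and aldehyde 21 and comes back to the route at 25. Bromine–lithium exchange of 6 (n-BuLi, THF, −78 °C) and acylation with N-methoxy-N-methylacetamide would give the methyl ketone F1, which LiN(SiMe3)2 and Me3SiCl convert into the trimethylsilyl enol ether F2. The SiCl4/bisphosphoramide Mukaiyama aldol of F2 with 21, a pairing of methyl ketone enol silane and aromatic aldehyde for which this catalysis is established, followed by the usual aqueous KF/NaHCO3 work-up, should give the (S)-β-hydroxy ketone F3. NaH in THF at 0 °C then closes ring C by SNAr to the (2S)-flavanone F4. Its potassium enolate (KN(SiMe3)2, THF, −78 °C) is hydroxylated with 3-phenyl-2-(phenylsulfonyl)oxaziridine on the face anti to the C2 aryl group to give the trans (2R,3R)-3-hydroxyflavanone F5. Brief treatment of F5 with HCl in MeOH at room temperature removes the three aryl acetals and should give 25.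

Step 11. Acid may add the liberated 7-OH and 4′-OH across the neighbouring prenyl and geranyl double bonds (chroman formation) while the slower C3 acetal is still being cleaved, and prolonged warming may epimerise C2 through opening of ring C to a ring B quinone methide. The fallback avoids protic acid; it sets out from 24 and comes back to the route at 25. Et3SiOTf and 2,2′-bipyridyl in CH2Cl2 at 0 °C should exchange the three aryl acetals for triethylsilyl ethers and convert the C3 acetal into a pyridinium acetal that hydrolyses on aqueous work-up, giving the tris(triethylsilyl) ether F6. Bu4NF buffered with AcOH in THF at 0 °C then frees the three phenols and should give 25.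

Step 9. Incomplete masking of the aldehyde would let n-BuLi add to the carbonyl group, and the allylic substitution may leak into SN2′ attack or lose the E geometry of the geranyl unit. The fallback uses no organolithium; it sets out from 16 and comes back to the route at 21. Miyaura borylation (B2pin2, Pd(dppf)Cl2, KOAc, dioxane, 80 °C) would give the pinacol boronate F7. Suzuki–Miyaura coupling of F7 with geranyl bromide 17 (Pd(PPh3)4, K2CO3, THF/H2O, 60 °C), in which the aryl group is delivered to the unsubstituted terminus of the allylpalladium intermediate, should give 21.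

Further compounds
F1 | step 10 | 1-[2-fluoro-4,6-bis(methoxymethoxy)-3-(3-methylbut-2-en-1-yl)phenyl]ethan-1-one | CC(=O)c1c(F)c(CC=C(C)C)c(OCOC)cc1OCOC
F2 | step 10 | ({1-[2-fluoro-4,6-bis(methoxymethoxy)-3-(3-methylbut-2-en-1-yl)phenyl]ethenyl}oxy)trimethylsilane | C=C(O[Si](C)(C)C)c1c(F)c(CC=C(C)C)c(OCOC)cc1OCOC
F3 | step 10 | (3S)-3-{3-[(2E)-3,7-dimethylocta-2,6-dien-1-yl]-4-(methoxymethoxy)phenyl}-1-[2-fluoro-4,6-bis(methoxymethoxy)-3-(3-methylbut-2-en-1-yl)phenyl]-3-hydroxypropan-1-one | CC(C)=CCC/C(C)=C/Cc1cc([C@H](CC(=O)c2c(F)c(CC=C(C)C)c(OCOC)cc2OCOC)O)ccc1OCOC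
F4 | step 10 | (2S)-2-{3-[(2E)-3,7-dimethylocta-2,6-dien-1-yl]-4-(methoxymethoxy)phenyl}-5,7-bis(methoxymethoxy)-8-(3-methylbut-2-en-1-yl)-2,3-dihydro-4H-chromen-4-one | CC(C)=CCC/C(C)=C/Cc1cc([C@H]2Oc3c(CC=C(C)C)c(OCOC)cc(OCOC)c3C(=O)C2)ccc1OCOC
F5 | step 10 | (2R,3R)-2-{3-[(2E)-3,7-dimethylocta-2,6-dien-1-yl]-4-(methoxymethoxy)phenyl}-3-hydroxy-5,7-bis(methoxymethoxy)-8-(3-methylbut-2-en-1-yl)-2,3-dihydro-4H-chromen-4-one | CC(C)=CCC/C(C)=C/Cc1cc([C@H]2Oc3c(CC=C(C)C)c(OCOC)cc(OCOC)c3C(=O)[C@@H]2O)ccc1OCOC
F6 | step 11 | (2R,3R)-2-{3-[(2E)-3,7-dimethylocta-2,6-dien-1-yl]-4-[(triethylsilyl)oxy]phenyl}-3-hydroxy-8-(3-methylbut-2-en-1-yl)-5,7-bis[(triethylsilyl)oxy]-2,3-dihydro-4H-chromen-4-one | CC(C)=CCC/C(C)=C/Cc1cc([C@H]2Oc3c(CC=C(C)C)c(O[Si](CC)(CC)CC)cc(O[Si](CC)(CC)CC)c3C(=O)[C@@H]2O)ccc1O[Si](CC)(CC)CC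
F7 | step 9 | 4-(methoxymethoxy)-3-(4,4,5,5-tetramethyl-1,3,2-dioxaborolan-2-yl)benzaldehyde | COCOc1ccc(C=O)cc1B1OC(C)(C)C(C)(C)O1
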